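Readings and results are calculated on assumed constants; noise was put on by code.

Take the day as your unit: the questions below come down to how many target lifetimes fit into the last days of a flask.

in all of them: free catalyst 0.5 mol%

|  | starting material | reagent | protic impurity | temperature | remark | time |
|---|---|---|---|---|---|---|
| amber | 34 mM | 1 equiv | 34 mM | 0 °C | run made earlier |  |
| blue | 17 mM | 1 equiv | 34 mM | 11 °C | run made earlier |  |
| ochre | 68 mM | 1 equiv | 34 mM | 0 °C | run made earlier |  |
| summer | 34 mM | 1.00 equiv | 34.0 mM | 5 °C | everything together at the start | 20 d |
| autumn | 34 mM | 1.00 equiv (fed, over 15 d) | 34.0 mM |  | the addition at −25 °C, then warmed to 5 °C; the feed brings no volume worth counting | 20 d |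
| dusk | 34 mM (fed, over 4.0 d) | 1.00 equiv | 34.0 mM | 5 °C | all else is in the flask from the start; the feed brings no volume worth counting | 20 d |
| winter | 34 mM (fed, over 15 d) | 1.00 equiv | 34.0 mM | 5 °C | all else is in the flask from the start; the feed brings no volume worth counting | 20 d |

- amber (time / d: target / %, over-reaction product / %): 1.67: 9.9, 6.9; 3.00: 11.7, 13.9; 5.00: 10.6, 28.3; 6.00: 8.9, 33.4; 8.00: 6.6, 43.4; 10.0: 4.7, 50.9; 12.0: 3.4, 55.4
- blue (time / d: target / %, over-reaction product / %): 0.833: 4.7, 7.6; 2.50: 2.4, 27.5; 5.00: 0.4, 41.0; 6.00: 0.1, 44.5; 10.0: 0.8, 49.4; 12.0: 1.1, 50.3; 15.0: 0.6, 51.0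
- ochre (time / d: target / %, over-reaction product / %): 0.833: 10.5, 2.9; 2.50: 18.0, 19.6; 5.00: 13.5, 45.4; 6.00: 11.5, 52.5; 10.0: 4.5, 71.1; 12.0: 1.2, 74.3; 15.0: 0.6, 76.9

(scatter of a reading: 0.5 percentage points)



* the flask that comes out highest in share of target in target plus over-reaction product, or "all alike" when all lie within 1.5 percentage points (summer / autumn / dusk / winter / all alike)
* share of target in target plus over-reaction product at the end, summer
* share of target in target plus over-reaction product at the end, autumn
* share of target in target plus over-reaction product at the end, dusk
* share of target in target plus over-reaction product at the end, winter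

Start from the balance of over-reaction product. If it forms from target in a first-order step, it grows at k·c(target), so k is the gain over a span divided by the mean target and the length of that span. Between 5.00 d and 8.00 d, the amber readings give 0.585 d⁻¹ at 0 °C. You may object that concentration could enter this step. But the ochre run, with twice the charge, reads 0.655 d⁻¹ at the same temperature, so I keep first order. The blue run reads 3.36 d⁻¹ at 11 °C, though roughly, since its target stands close to the scatter. Because 5 °C lies close to the middle of those temperatures, I take the geometric mean, 1.40 d⁻¹. This gives the target lifetime, the time in which target left to itself falls by a factor e, of 0.713 d.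

A first estimate for autumn follows. Its warm stretch of 5.00 d holds 7.01 lifetimes, so a stock of target would shrink to 0.0900%. The objection is that target is still being made: in the amber run, target plus over-reaction product still climbs at 10.0 d. So treat target as a quasi-steady state, with c(target) equal to the making rate r times the lifetime, and the share equal to r·τ over the total made. The amber run shows r falling from 0.0665 d⁻¹ to 0.0280 d⁻¹ of the charge. I take their mean, 0.0473 d⁻¹, which gives target 3.37%. Guessing that autumn gets as far as the amber run did by 10.0 d, with total 55.6%, my share is 6.06%. Summer, dusk and winter stay at 5 °C throughout, so I expect their making to have faded by the end, and I pick autumn.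

The forecast says autumn, with 0.01% for summer, 7% for autumn, 0.02% for dusk and 0% for winter, since in autumn “reaction is still running”.

The flasks give 0.0478% for summer, 7.99% for autumn, 0.0966% for dusk and 1.44% for winter, so autumn is highest.

    starting material + free catalyst → catalyst intermediate A (k = 1.10 M⁻¹ min⁻¹, Ea = 64.0 kJ mol⁻¹)
    reagent + catalyst intermediate A → catalyst intermediate B (k = 4.10 M⁻¹ min⁻¹, Ea = 50.0 kJ mol⁻¹)
    catalyst intermediate B → free catalyst + target (k = 0.180 min⁻¹, Ea = 80.0 kJ mol⁻¹)
    starting material + protic impurity → quenched substrate (k = 0.00270 M⁻¹ min⁻¹, Ea = 57.0 kJ mol⁻¹)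
    target → over-reaction product (k = 8.90 × 10⁻⁴ min⁻¹, Ea = 94.0 kJ mol⁻¹)
    (constants at 5 °C)

The constant of the last step gives a target lifetime at 5 °C of 0.780 d, beside my 0.713 d from the readings, so in autumn at 20.0 d, with target at 4.12%, over-reaction product grows at 0.0528 d⁻¹ of the charge, and this lifetime is shorter than the 8.2 d half-life of reagent in its step with catalyst intermediate A at that time. In the neighbouring flask with 8.5 mM of starting material, target stands at 1.91% beside 16.5% of over-reaction product, so the same lifetime of 0.780 d gives 0.0245 d⁻¹ of the charge, and its share is 10.4%.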